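A leftover is where we start: Sunday's run, which is this very flask, still reads 47.6% of its X at 10.0 min, and its J readings have stayed level within their scatter since 5.00 min.

| setting | Sunday's | Monday's | flask |
|---|---|---|---|
| X | 0.30 M | 0.15 M | 0.30 M |
| G | 0.30 M | 0.30 M | 0.300 M |
| temperature | 25 °C | 10 °C | 25 °C |
| remark | the very flask that is asked about, followed so far | run made earlier |  |
| time |  |  | 10 min |

| run | time / min | J / % | X / % |
|---|---|---|---|
| Sunday's | 0.833 | 0.8 | 99.1 |
| Sunday's | 2.50 | 44.2 | 55.5 |
| Sunday's | 5.00 | 50.4 | 48.0 |
| Sunday's | 8.00 | 50.6 | 49.0 |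
| Sunday's | 10.0 | 51.0 | 47.6 |
| Monday's | 0.333 | 0.1 | 100.0 |
| Monday's | 0.667 | 0 | 100.5 |
| Monday's | 1.00 | 0.4 | 100.2 |
| Monday's | 2.00 | 0.4 | 100.0 |
| Monday's | 4.00 | 1.4 | 98.5 |

(scatter of a reading: 0.5 percentage points)

- grey: at 10 min raise the temperature by 10 K, then wait 5.0 min
- green: at 10 min take out 90% of the L then present, then wait 5.0 min
- blue: change nothing and wait 5.0 min more
- violet: at 10 min add G, 50.0% of the amount charged, then wait 5.0 min

1. J, in percent of the X first charged, at 10 min
2. which option adds most J ("none" when 2 percentage points or less is all one gets) (grey / green / blue / violet / none)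
3. J present, in percent of the X first charged, after green
4. J present, in percent of the X first charged, after violet

- additions leave the volume as it is

We build the flask up one process at a time. With the main step alone, X + G → J + L, each G that reacts makes one J, and with 0.30 M of X against 0.30 M of G, J climbs until both charges are used.

Now let L speed its own making. That gives Sunday's lag and jump, with J at 0.8% after 0.833 min and 44.2% after 2.50 min, but the end point stays the same.

The third addition is a leak of G into something unseen, and this one moves the end point. While the flask waits for L, each G stands at a fork: it meets X or it leaves. G then becomes the limiting reagent, and J stops where the supply of G ends. G is not among the readings, so this is our bet, made on the sharp stop in Sunday's run: J rises by 43 percentage points in one interval and by 6.2 points in the next, longer one.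

So we carry one number, the G yield, meaning the J made per G charged:

plateau of J = 50.7%

G yield = 50.7% × 0.30 M / 0.300 M = 0.507

violet gain = 0.507 × 50.0% × 0.300 M / 0.30 M = 25 points

By our reckoning J now stands at 50.7%. Blue, green and grey bring no G, so we expect them to add nothing and green to stay at 50.7%. Violet is our choice for best, and at the yield of the first charge it reaches 75.7%.

The forecast reads the stop differently, as “an equilibrium X + G ⇌ J + L with K ≈ 1.1”. It gives 50.8% (50.1% to 51.5%) for now, green as best, 65% (57% to 67%) after green and 61% (57% to 74%) after violet.

The flask gives 50.6% at 10 min, with G at 0% of its charge. Best is violet, which reaches 89.3%, while green stays at 50.6%.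

    X → Z (k = 3.12 × 10⁻⁵ s⁻¹, Ea = 100 kJ mol⁻¹)
    X + G → J + L (k = 2.22 × 10⁻⁵ M⁻¹ s⁻¹, Ea = 80.0 kJ mol⁻¹)
    X + G + L → J + 2 L (k = 1.31 M⁻² s⁻¹, Ea = 35.0 kJ mol⁻¹)
    G → E (k = 0.00593 s⁻¹, Ea = 76.0 kJ mol⁻¹)
    (constants at 25 °C)

In the flask at 1.77 min, the L-assisted step was using G 3.7 times as fast as G → E, and the violet dose gave 0.774 J per G added, more than the 0.507 of the first charge. In a neighbouring flask with 1.2 M of G, the G yield promises 0.608 M of J against 0.30 M of X, so X should take over as the charge that ends first. Computed, J in that flask stands at 99.9% at 10 min, with X at 0% and G at 2.0% of their charges.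

(The earlier runs and the new flask were computed for an exercise.)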